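**Plan**
- Retrosynthesis cuts, in this order: the five benzyl ethers; the C4–C4a acyl–aryl bond of the flavanone; the O1–C2 benzylic aryl ether; the C2 carbinol back to a β-keto ester and then to an aldehyde plus a diazoacetate (C3, C4); the diaryl ether at the linker ring (SNAr); the flavonol 3-OH.
- Forward: the kaempferol tricycle comes intact from apigenin (benzylation, C3 hydroxylation). 4-Fluorobenzaldehyde supplies flavanone ring B and C2, and 3,5-bis(benzyloxy)phenol supplies ring A and O1. Flavanone ring C is the only ring built, and it is closed last, by C–C bond formation.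
- Enabling feature: flavanone ring A is a phloroglucinol ring. In the 3,5-dioxygenated aryl ether the two carbons ortho to O1 (future C4a and C8) are equivalent, and each is ortho, ortho and para to three oxygens. The tethered acyl carbon can therefore form only one six-membered ketone, and should do so without a Lewis acid.
- Stereochemistry: C2 is set as the (R)-carbinol by asymmetric transfer hydrogenation, inverted to (S) in the Mitsunobu etherification, and is not a reacting atom afterwards; the closed flavanone never meets base.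

Key step: step 8

Remarks: flavanone atoms are numbered O1, C2, C3, C4 (C=O), C4a, C5–C8, C8a. Kf stands for the 5,7-bis(benzyloxy)-2-[4-(benzyloxy)phenyl]-4-oxo-4H-chromen-3-yl group (tri-O-benzylkaempferol bonded through C3).

**Step 1**
Reactants: 1 apigenin
Product: 2 5,7-bis(benzyloxy)-2-[4-(benzyloxy)phenyl]-4H-chromen-4-one
Conditions: BnBr (excess), K2CO3, DMF, 80 °C
Reagents that add atoms: benzyl bromide, BrCc1ccccc1
Why: Williamson O-benzylation of all three phenols, the chelated 5-OH being the slowest and the reason for excess bromide and heat; no stereocentre is involved.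

**Step 2**
Reactants: 2 5,7-bis(benzyloxy)-2-[4-(benzyloxy)phenyl]-4H-chromen-4-one
Product: 4 5,7-bis(benzyloxy)-2-[4-(benzyloxy)phenyl]-3-hydroxy-4H-chromen-4-one, via flavone 2,3-epoxide 3 (not isolated)
Conditions: DMDO (acetone), CH2Cl2, 0 °C to rt; then p-TsOH·H2O (cat.), rt
Reagents that add atoms: dimethyldioxirane, CC1(C)OO1
Why: Dioxirane epoxidation of the enol-ether C2=C3 bond of a flavone, followed by acid-catalysed opening at C2 (oxocarbenium stabilised by O1 and the aryl group) and loss of H3, is the known flavone-to-flavonol oxidation.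

**Step 3**
Reactants: 4 5,7-bis(benzyloxy)-2-[4-(benzyloxy)phenyl]-3-hydroxy-4H-chromen-4-one; 5 4-fluorobenzaldehyde
Product: 6 4-[(Kf)oxy]benzaldehyde
Conditions: Cs2CO3, DMF, 90 °C, N2
Reagents that add atoms: none
Why: Nucleophilic aromatic substitution (addition–elimination) by the acidic 3-oxide of the flavonol at the fluorine-bearing carbon para to the formyl group, the standard diaryl ether synthesis with 4-fluorobenzaldehyde.

**Step 4**
Reactants: 6 4-[(Kf)oxy]benzaldehyde
Product: 7 ethyl 3-{4-[(Kf)oxy]phenyl}-3-oxopropanoate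
Conditions: N2CHCO2Et, NbCl5 (5 mol %), CH2Cl2, rt
Reagents that add atoms: ethyl diazoacetate, CCOC(=O)C=[N+]=[N-]
Why: Roskamp homologation, in which the Lewis-acid-activated aldehyde adds the diazo carbon and a 1,2-hydride shift with loss of N2 gives the β-keto ester directly.

**Step 5**
Reactants: 7 ethyl 3-{4-[(Kf)oxy]phenyl}-3-oxopropanoate
Product: 8 ethyl (3R)-3-hydroxy-3-{4-[(Kf)oxy]phenyl}propanoate
Conditions: RuCl(p-cymene)[(R,R)-TsDPEN] (1 mol %), HCO2H/Et3N (5:2), DMF, 40 °C
Reagents that add atoms: none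
Why: Noyori–Ikariya asymmetric transfer hydrogenation of an aryl ketone, in which the (R,R)-ligand should deliver hydride to the Si face and so give the (R)-benzylic carbinol, as it does for acetophenone-type ketones and β-keto esters.

**Step 6**
Reactants: 8 ethyl (3R)-3-hydroxy-3-{4-[(Kf)oxy]phenyl}propanoate; 9 3,5-bis(benzyloxy)phenol
Product: 10 ethyl (3S)-3-[3,5-bis(benzyloxy)phenoxy]-3-{4-[(Kf)oxy]phenyl}propanoate
Conditions: PPh3, DIAD, THF, 0 °C to rt
Reagents that add atoms: none
Why: Mitsunobu etherification, in which the aryloxide of 9 displaces the benzylic oxyphosphonium by SN2 with inversion, turning the (R)-carbinol into the (S)-aryl ether.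

**Step 7**
Reactants: 10 ethyl (3S)-3-[3,5-bis(benzyloxy)phenoxy]-3-{4-[(Kf)oxy]phenyl}propanoate
Product: 11 (3S)-3-[3,5-bis(benzyloxy)phenoxy]-3-{4-[(Kf)oxy]phenyl}propanoic acid
Conditions: LiOH·H2O, THF/H2O, 0 °C; then 1 M HCl
Reagents that add atoms: lithium hydroxide, [Li+].[OH-]
Why: Saponification of an unhindered ethyl ester at 0 °C should be much faster than α-deprotonation, so the β-aryloxy group is not expelled, and the carboxylate formed can no longer eliminate; the stereocentre is not a reacting atom.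

**Step 8**
Reactants: 11 (3S)-3-[3,5-bis(benzyloxy)phenoxy]-3-{4-[(Kf)oxy]phenyl}propanoic acid
Product: 13 (2S)-5,7-bis(benzyloxy)-2-{4-[(Kf)oxy]phenyl}-2,3-dihydro-4H-chromen-4-one, via mixed trifluoroacetic anhydride 12 (not isolated)
Conditions: (CF3CO)2O, CH2Cl2, 0 °C to rt
Reagents that add atoms: none
Why: Acid 11 and trifluoroacetic anhydride give the mixed anhydride 12, whose non-fluorinated acyl group is transferred as an acylium equivalent to the ring carbon ortho to the ether oxygen O1, and the Wheland intermediate then loses a proton; this is intramolecular Friedel–Crafts acylation, the standard closure of 3-aryloxypropanoic acids to chroman-4-ones. Ring C closes as a six-membered ring by 6-exo-trig attack of the arene carbon on the acyl carbon. No stereocentre is formed; C2 is not a reacting atom and keeps the S configuration installed in step 6. Regioselectivity needs nothing beyond the substrate: the two carbons ortho to O1 are equivalent by the local symmetry of the 3,5-bis(benzyloxy)phenoxy ring, each is ortho, ortho and para to three oxygen donors, and the equally activated para carbon cannot be reached by the three-atom tether. Chemoselectivity rests on the same activation, so ring closure should outrun trifluoroacetylation and any intermolecular acylation of the chromone ring A (deactivated by its C4 carbonyl) or of the para-disubstituted linker ring. Configurational integrity is secured by the absence of Lewis acid and base and by the low temperature, so that the benzylic C2–O1 bond, whose cation would be destabilised by the adjacent CH2C(=O) group, should neither ionise nor eliminate before the ketone forms.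

**Step 9**
Reactants: 13 (2S)-5,7-bis(benzyloxy)-2-{4-[(Kf)oxy]phenyl}-2,3-dihydro-4H-chromen-4-one
Product: 14 (2S)-5,7-dihydroxy-2-(4-{[5,7-dihydroxy-2-(4-hydroxyphenyl)-4-oxo-4H-chromen-3-yl]oxy}phenyl)-2,3-dihydro-4H-chromen-4-one
Conditions: H2 (1 atm), Pd/C, THF/MeOH, rt
Reagents that add atoms: none
Why: Catalytic hydrogenolysis of the five benzyl aryl ethers under neutral conditions, which flavanone and flavonol cores normally survive, should release all six phenols without touching C2.

**Compound list**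
1 | apigenin (5,7-dihydroxy-2-(4-hydroxyphenyl)-4H-chromen-4-one) | O=c1cc(-c2ccc(O)cc2)oc2cc(O)cc(O)c12 | starting material
2 | 5,7-bis(benzyloxy)-2-[4-(benzyloxy)phenyl]-4H-chromen-4-one | O=c1cc(-c2ccc(OCc3ccccc3)cc2)oc2cc(OCc3ccccc3)cc(OCc3ccccc3)c12 | intermediate
3 | 2,3-epoxide of 2 (racemic, cis-fused oxirane across C2–C3) | O=C1C2OC2(c2ccc(OCc3ccccc3)cc2)Oc2cc(OCc3ccccc3)cc(OCc3ccccc3)c12 | intermediate
4 | 5,7-bis(benzyloxy)-2-[4-(benzyloxy)phenyl]-3-hydroxy-4H-chromen-4-one (5,7,4'-tri-O-benzylkaempferol) | O=c1c(O)c(-c2ccc(OCc3ccccc3)cc2)oc2cc(OCc3ccccc3)cc(OCc3ccccc3)c12 | intermediate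
5 | 4-fluorobenzaldehyde | O=Cc1ccc(F)cc1 | starting material
6 | 4-[(Kf)oxy]benzaldehyde | O=Cc1ccc(Oc2c(-c3ccc(OCc4ccccc4)cc3)oc3cc(OCc4ccccc4)cc(OCc4ccccc4)c3c2=O)cc1 | intermediate
7 | ethyl 3-{4-[(Kf)oxy]phenyl}-3-oxopropanoate | CCOC(=O)CC(=O)c1ccc(Oc2c(-c3ccc(OCc4ccccc4)cc3)oc3cc(OCc4ccccc4)cc(OCc4ccccc4)c3c2=O)cc1 | intermediate
8 | ethyl (3R)-3-hydroxy-3-{4-[(Kf)oxy]phenyl}propanoate | CCOC(=O)C[C@H](c1ccc(Oc2c(-c3ccc(OCc4ccccc4)cc3)oc3cc(OCc4ccccc4)cc(OCc4ccccc4)c3c2=O)cc1)O | intermediate
9 | 3,5-bis(benzyloxy)phenol | Oc1cc(OCc2ccccc2)cc(OCc2ccccc2)c1 | starting material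
10 | ethyl (3S)-3-[3,5-bis(benzyloxy)phenoxy]-3-{4-[(Kf)oxy]phenyl}propanoate | CCOC(=O)C[C@@H](c1ccc(Oc2c(-c3ccc(OCc4ccccc4)cc3)oc3cc(OCc4ccccc4)cc(OCc4ccccc4)c3c2=O)cc1)Oc1cc(OCc2ccccc2)cc(OCc2ccccc2)c1 | intermediate
11 | (3S)-3-[3,5-bis(benzyloxy)phenoxy]-3-{4-[(Kf)oxy]phenyl}propanoic acid | OC(=O)C[C@@H](c1ccc(Oc2c(-c3ccc(OCc4ccccc4)cc3)oc3cc(OCc4ccccc4)cc(OCc4ccccc4)c3c2=O)cc1)Oc1cc(OCc2ccccc2)cc(OCc2ccccc2)c1 | intermediate
12 | mixed anhydride of 11 with trifluoroacetic acid, (3S) | O=C(C[C@@H](c1ccc(Oc2c(-c3ccc(OCc4ccccc4)cc3)oc3cc(OCc4ccccc4)cc(OCc4ccccc4)c3c2=O)cc1)Oc1cc(OCc2ccccc2)cc(OCc2ccccc2)c1)OC(=O)C(F)(F)F | intermediate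
13 | (2S)-5,7-bis(benzyloxy)-2-{4-[(Kf)oxy]phenyl}-2,3-dihydro-4H-chromen-4-one | O=C1C[C@@H](c2ccc(Oc3c(-c4ccc(OCc5ccccc5)cc4)oc4cc(OCc5ccccc5)cc(OCc5ccccc5)c4c3=O)cc2)Oc2cc(OCc3ccccc3)cc(OCc3ccccc3)c21 | intermediate
14 | (2S)-5,7-dihydroxy-2-(4-{[5,7-dihydroxy-2-(4-hydroxyphenyl)-4-oxo-4H-chromen-3-yl]oxy}phenyl)-2,3-dihydro-4H-chromen-4-one (CNP0144321.1) | O=C1C[C@@H](c2ccc(Oc3c(-c4ccc(O)cc4)oc4cc(O)cc(O)c4c3=O)cc2)Oc2cc(O)cc(O)c21 | target

**Summary**
Total step count: 9. Longest linear sequence: 9 steps (1 to 14); compounds 5 and 9 enter as purchased fragments.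

**Steps most likely to fail**

Step 8. The risk is acid-promoted ionisation of the benzylic C2–O1 bond before the ketone forms, which would erode the configuration or expel the aryloxy group, together with competing trifluoroacetylation of the activated ring. The fallback closes ring C through the O1–C2 bond instead. It sets out from aldehyde 6 and comes back at 13. Claisen–Schmidt condensation of 6 with purchased 1-[2,4-bis(benzyloxy)-6-hydroxyphenyl]ethanone (KOH, EtOH/THF, rt) should give (E)-1-[2,4-bis(benzyloxy)-6-hydroxyphenyl]-3-{4-[(Kf)oxy]phenyl}prop-2-en-1-one F1. Oxa-Michael ring closure (NaOAc, EtOH, reflux) should give racemic 5,7-bis(benzyloxy)-2-{4-[(Kf)oxy]phenyl}-2,3-dihydro-4H-chromen-4-one F2. Preparative HPLC on a chiral stationary phase then separates the (2S)-enantiomer, which is 13; the other enantiomer can be re-equilibrated with base through the chalcone and recycled.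

Step 6. The risk is dehydration of the activated β-hydroxy ester to the cinnamate (elimination across the acidic α-CH2) and partial ionisation at the benzylic carbon, which would lower the enantiomeric purity. The fallback moves the etherification to the alcohol oxidation level, where no acidic α-hydrogen exists. It sets out from 8 and comes back at 11. Reduction of the ester (LiBH4, THF, 0 °C; the vinylogous-ester carbonyl of the chromone should be the slower site) gives (1R)-1-{4-[(Kf)oxy]phenyl}propane-1,3-diol F3. Selective silylation of the primary hydroxyl (TBSCl, imidazole, CH2Cl2, 0 °C) gives (1R)-3-[(tert-butyldimethylsilyl)oxy]-1-{4-[(Kf)oxy]phenyl}propan-1-ol F4. Mitsunobu etherification with 9 (PPh3, DIAD, THF) inverts the centre and gives tert-butyl{(3S)-3-[3,5-bis(benzyloxy)phenoxy]-3-{4-[(Kf)oxy]phenyl}propoxy}dimethylsilane F5. Desilylation (Bu4NF, THF) gives (3S)-3-[3,5-bis(benzyloxy)phenoxy]-3-{4-[(Kf)oxy]phenyl}propan-1-ol F6. Oxidation (TEMPO cat., PhI(OAc)2, MeCN/H2O) takes the primary alcohol to acid 11 under non-basic conditions.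

Step 3. The risk is slow substitution at the hindered, weakly nucleophilic 3-oxide, with base-induced oxidative degradation of the flavonol at the temperature needed. The fallback replaces the addition–elimination by an oxidative copper-mediated coupling. It sets out from 4 and comes back at 6: Chan–Lam arylation of 4 with (4-formylphenyl)boronic acid (Cu(OAc)2, pyridine, 4 Å molecular sieves, CH2Cl2, air, rt) should give 6 at room temperature. It makes no compound outside the list (entry F0).

**Further compounds**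
F0 | step 3 | none | none
F1 | step 8 | (E)-1-[2,4-bis(benzyloxy)-6-hydroxyphenyl]-3-{4-[(Kf)oxy]phenyl}prop-2-en-1-one | O=C(/C=C/c1ccc(Oc2c(-c3ccc(OCc4ccccc4)cc3)oc3cc(OCc4ccccc4)cc(OCc4ccccc4)c3c2=O)cc1)c1c(O)cc(OCc2ccccc2)cc1OCc1ccccc1
F2 | step 8 | racemic 5,7-bis(benzyloxy)-2-{4-[(Kf)oxy]phenyl}-2,3-dihydro-4H-chromen-4-one | O=C1CC(c2ccc(Oc3c(-c4ccc(OCc5ccccc5)cc4)oc4cc(OCc5ccccc5)cc(OCc5ccccc5)c4c3=O)cc2)Oc2cc(OCc3ccccc3)cc(OCc3ccccc3)c21
F3 | step 6 | (1R)-1-{4-[(Kf)oxy]phenyl}propane-1,3-diol | OCC[C@H](c1ccc(Oc2c(-c3ccc(OCc4ccccc4)cc3)oc3cc(OCc4ccccc4)cc(OCc4ccccc4)c3c2=O)cc1)O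
F4 | step 6 | (1R)-3-[(tert-butyldimethylsilyl)oxy]-1-{4-[(Kf)oxy]phenyl}propan-1-ol | CC(C)(C)[Si](C)(C)OCC[C@H](c1ccc(Oc2c(-c3ccc(OCc4ccccc4)cc3)oc3cc(OCc4ccccc4)cc(OCc4ccccc4)c3c2=O)cc1)O
F5 | step 6 | tert-butyl{(3S)-3-[3,5-bis(benzyloxy)phenoxy]-3-{4-[(Kf)oxy]phenyl}propoxy}dimethylsilane | CC(C)(C)[Si](C)(C)OCC[C@@H](c1ccc(Oc2c(-c3ccc(OCc4ccccc4)cc3)oc3cc(OCc4ccccc4)cc(OCc4ccccc4)c3c2=O)cc1)Oc1cc(OCc2ccccc2)cc(OCc2ccccc2)c1
F6 | step 6 | (3S)-3-[3,5-bis(benzyloxy)phenoxy]-3-{4-[(Kf)oxy]phenyl}propan-1-ol | OCC[C@@H](c1ccc(Oc2c(-c3ccc(OCc4ccccc4)cc3)oc3cc(OCc4ccccc4)cc(OCc4ccccc4)c3c2=O)cc1)Oc1cc(OCc2ccccc2)cc(OCc2ccccc2)c1
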